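## Structural features

The target is built from two 7-methoxycoumarins and one cyclohexene (ring C). Coumarin A is bonded through its C6 to the ring C methine C1'; coumarin B is bonded through its C8 to C8' of an E-configured ethene bridge C7'=C8', whose other end sits on the quaternary carbon C6' (ring C is numbered C1' to C6', with C2'=C3' and the vinylic methyl on C3'). C1' (S; tertiary, benzylic and allylic) and C6' (S; all-carbon quaternary) are the only stereocentres and they are neighbours; the aryl group and the ethene bridge are cis, the C6' methyl trans to the aryl group. Ring C has the substitution pattern of a Diels–Alder adduct of a 1-aryl-3-methylbuta-1,3-diene and a 2-methylpropenyl-type dienophile. Fragile groups are the two lactones (hydride, hydroxide, organolithiums), the styrene-type bond C7'=C8' that carries an arene with two ortho oxygens (acid, light), and the 1,5-diene C3'=C2'–C1'–C6'–C7'=C8' at very high temperature. The difficulty is twofold: two adjacent centres, one quaternary, in one absolute sense, and the bond from the neopentyl alkene carbon C8' to C8 of coumarin B, a position wedged between the methoxy-bearing C7 and the oxygen-bearing C8a. The key step exploits the fact that the benzene ring of coumarin B (C4a, C5, C6, C7–OCH3, C8, C8a–O) is a 2-substituted resorcinol monoether, the signature of a vinylketene–alkoxyalkyne benzannulation, so that C8 can enter as an alkyne carbon.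

## Logic of the disconnections

**26 to 23.** The bonds C3=C4 and O1–C2 of coumarin B are cut. The pyranone is the most nucleophile-sensitive part of the second coumarin and is best made last, from an ortho-hydroxy aldehyde and a two-carbon ylide. One ring and two carbons are removed. The forward step must reach the cis-cinnamate geometry needed for lactonisation without touching coumarin A or C7'=C8'.

**23 to 21.** The bond C4–C4a is cut. The formyl carbon sits ortho to the phenol oxygen and para to OCH3, the single position to which a chelated phenoxide directs, since the other ortho position (C8) is occupied. This leaves a plain phenol. The forward step must be ortho-specific and non-acidic.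

**21 to 13 and 16 (key).** The bonds C8–C8a, C6–C7 and C4a–C8a are cut. The whole benzene ring of coumarin B disappears, and the hindered C8–C8' junction becomes an ordinary sp–sp2 bond of an enyne. The forward step must join the ketene carbonyl carbon to the alkyne carbon remote from oxygen. It must run under neutral conditions, and it must use an ynol ether that cannot fragment on heating, which is why the ether group is methyl.

**16 to 15 to 14.** The C=C bond of 16 comes from loss of HBr, and the C–Br bond from a carboxyl group by decarboxylative bromination. 16 is volatile and polymerises, so the forward steps must deliver it fresh and free of amine.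

**13 to 12.** The bond between C8' and the alkyne carbon is cut. A cross-coupling of an alkenyl iodide with a methoxyethynyl metal introduces the sensitive ynol ether only one step before it is consumed. The forward step must retain the E geometry and must not expose the lactone to a basic acetylide.

**12 to 11.** The bond C7'=C8' is cut. The iodoalkene is a one-carbon homologue of an aldehyde that has no α-hydrogen and therefore cannot epimerise. The forward step must be E-selective at a neopentyl aldehyde.

**11 to 9 and 10.** The bonds C1'–C6' and C4'–C5' are cut, the [4+2] retron of a cyclohexene with C2'=C3'. Ring C, the quaternary centre and both stereocentres are removed in one operation, which shortens the approach to 11 considerably compared with a ring contraction of a lactone. The forward step needs the "ortho/para" orientation (inherent in 9), the formyl-endo topology (cis) and catalyst control of the face of 10.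

**9 to 7 to 5 and 6.** The terminal C=CH2 of 9 comes from dehydration of 7, so the dimerisation-prone diene is stored as its stable alcohol. The bond between C6 of coumarin A and the alkenyl carbon comes from an arylation of 6. The arylation must give the E alkene, and the elimination can only run toward a methyl group.

**5 to 4 to 1 and 2.** The O–CH3 bond is cut, then C4–C4a and O1–C2 of coumarin A. The arene is bought with the bromine already in the position that becomes C6. Ring closure must take the position para to the second hydroxyl.

## Other disconnections considered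

**Alternative 1:** The cut is C1'–C6' of ring C, with an acyl oxygen returned to C3', so that ring C is traded for a δ-lactone.
- **Forward key step:** the silyl ketene acetal of (6S)-6-[(E)-2-(7-methoxy-2-oxochromen-6-yl)ethenyl]-3,6-dimethyloxan-2-one A2 rearranges [3,3] through the boat-like transition state that its two-carbon tether enforces. The product would be (1R,2R)-2-(7-methoxy-2-oxochromen-6-yl)-1,4-dimethylcyclohex-3-ene-1-carboxylic acid A1.
- **In its favour:** the cis relation of aryl and carboxyl follows from the geometry of a cyclic boat and an E alkene, and one carbinol centre is transferred to both new centres.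
- **Against it here:** A2 is needed as a single enantiomer at a tertiary allylic carbinol, a hard centre to set (a 1,1-dialkylethene is a poor substrate class for asymmetric dihydroxylation). Enolisation needs a strong amide base beside the coumarin lactone. A2 is a tertiary cinnamyl-type ester that ionises easily. A1 must then be brought to the aldehyde oxidation level beside the lactone.
- **Structure:** it solves ring C, not coumarin B; it would replace steps 3 to 5 of the chosen route and feed the same endgame.
- **Mechanism:** both ring C constructions are concerted pericyclic events. In relative configuration the alternative is the better one, because cis is enforced and does not rest on an endo preference. In absolute configuration the chosen plan is better, because a catalyst sets it directly.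
- **Step economy:** about nine steps to the level of 11, against five.

**Alternative 2:** The cut is C4a–C5 in the benzene ring of coumarin A, which opens that arene into a tricarbonyl chain.
- **Forward key step:** acid unmasks the acetal of methyl 6-(6-ethenyl-3,6-dimethylcyclohex-2-enyl)-7,7-dimethoxy-3,5-dioxoheptanoate A4 (ring C as in 26). The doubly activated methylene attacks the aldehyde, and dehydration and enolisation would give methyl 5-[(1S,6S)-6-ethenyl-3,6-dimethylcyclohex-2-en-1-yl]-2,4-dihydroxybenzoate A3.
- **In its favour:** the oxygen pattern is unambiguous, the two hydroxyls are differentiated by the hydrogen bond to the ester, and no transition metal is needed at C1'.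
- **Against it here:** the arene of coumarin A is the commodity 1, and its bond to C1' costs nothing in the chosen route. A4 needs ring C with both stereocentres made in an aliphatic series, without the aryl group that steers the cycloaddition. The polyketo chain is prone to retro-Claisen cleavage and pyranone formation. After A3, four more steps lead to coumarin A, and coumarin B is still missing.
- **Mechanism:** an ionic aldol–dehydration, against a pericyclic cascade. In regiochemical certainty and in forming no stereocentre the two benzannulations are equal. In mildness of conditions the alternative is the better, since it needs no strained and volatile partner such as 16.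
- **Structure:** it places the de novo arene where attachment is easy, whereas the chosen plan places it at the hindered C8.
- **Step economy:** well behind, more than fifteen steps.

**Alternative 3:** The cut is C2'=C3'.
- **Forward key step:** the second-generation Grubbs catalyst RuCl2(=CHPh)(H2IMes)(PCy3) loads on the vinyl group at C1' of (2R,3R)-3-(7-methoxy-2-oxochromen-6-yl)-2-methyl-2-(3-methylbut-3-enyl)pent-4-enal A6, closes onto the 1,1-disubstituted terminus and releases ethylene. The product would be (1R,2R)-2-(7-methoxy-2-oxochromen-6-yl)-1,4-dimethylcyclohex-3-ene-1-carbaldehyde A5, which is identical with 11.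
- **Origin of A6:** a stereoconvergent α-allylation of racemic 2,5-dimethylhex-5-enal A7 with racemic 6-(1-hydroxyprop-2-enyl)-7-methoxychromen-2-one A8, under a chiral primary amine together with [Ir(cod)Cl]2 and a chiral phosphoramidite.
- **In its favour:** metathesis is neutral and tolerates the lactone. The two catalysts control the two stereocentres independently, so any stereoisomer is within reach; on this point the alternative is better than the chosen cycloaddition, whose cis outcome rests on the endo preference.
- **Against it here:** enamine allylation of an α,α-dialkyl aldehyde to a quaternary centre next to a branched aryl-allyl terminus is the least developed part of that chemistry, and A7 and A8 each need a short synthesis.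
- **Structure:** equal, since the same aldehyde is reached and the endgame is unchanged.
- **Mechanism:** two catalytic events and a metathesis, against one concerted cycloaddition.
- **Step economy:** about eight steps to 11, against five.

Key step: step 10

Assumption: the (R)-configured oxazaborolidinium catalyst of step 5 is taken to leave the Si face of C2 of 10 open, as the formyl C–H···O binding model for 2-substituted acroleins predicts; if the sense were the reverse, the (S)-catalyst would be used with no other change.

Remark: 13 and 21 were checked atom by atom against 26; both carry ring C in the (1S,6S) configuration and the oxygen pattern that the annulation needs, so no structure had to be corrected.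

## Route

Step 1
Reactants: 1 4-bromobenzene-1,3-diol (4-bromoresorcinol); 2 (RS)-2-hydroxybutanedioic acid (malic acid)
Product: 4 6-bromo-7-hydroxychromen-2-one, via 3-oxopropanoic acid 3 (not isolated)
Conditions: conc. H2SO4, 110 °C
Reagents that add atoms: none
Why: Pechmann condensation; sulfuric acid decarbonylates 2 to 3, which attacks 1 at the only activated free position (ortho to one hydroxyl, para to the other), and lactonisation then places bromine at C6 and the free hydroxyl at C7.

Step 2
Reactants: 4 6-bromo-7-hydroxychromen-2-one
Product: 5 6-bromo-7-methoxychromen-2-one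
Conditions: MeI, K2CO3, acetone, 56 °C
Reagents that add atoms: iodomethane, CI
Why: Williamson ether synthesis on the acidic 7-hydroxyl; carbonate in acetone does not open the lactone.

Step 3
Reactants: 5 6-bromo-7-methoxychromen-2-one; 6 2-methylbut-3-en-2-ol
Product: 7 6-[(E)-3-hydroxy-3-methylbut-1-enyl]-7-methoxychromen-2-one
Conditions: Pd(OAc)2 (5 mol %), P(o-tol)3 (10 mol %), Et3N, DMF, 100 °C
Reagents that add atoms: none
Why: Mizoroki–Heck reaction; the aryl group adds to the terminal alkene carbon, and syn β-hydride elimination can only use the benzylic hydrogen because the carbinol carbon has none, which gives the E alkene.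

Step 4
Reactants: 7 6-[(E)-3-hydroxy-3-methylbut-1-enyl]-7-methoxychromen-2-one
Product: 9 7-methoxy-6-[(E)-3-methylbuta-1,3-dienyl]chromen-2-one, via tertiary sulfamate ester 8 (not isolated)
Conditions: Burgess reagent (Et3N+–SO2–N−–CO2Me), toluene, 60 °C
Reagents that add atoms: none
Why: Burgess dehydration; the alcohol is sulfamoylated to 8, and syn elimination can only take a methyl hydrogen, so the 1,3-diene forms with the E styrene bond untouched. The conditions are neutral, and 9 is used at once because such dienes dimerise on standing.

Step 5
Reactants: 9 7-methoxy-6-[(E)-3-methylbuta-1,3-dienyl]chromen-2-one; 10 2-methylprop-2-enal (methacrolein)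
Product: 11 (1R,2R)-2-(7-methoxy-2-oxochromen-6-yl)-1,4-dimethylcyclohex-3-ene-1-carbaldehyde
Conditions: (R)-o-tolyl-CBS-oxazaborolidine (C24H24BNO, 20 mol %) with HNTf2 (16 mol %), 10 (4 equiv), CH2Cl2, −78 → −40 °C
Reagents that add atoms: none
Why: Catalytic enantioselective Diels–Alder reaction of a 2-substituted acrolein under chiral oxazaborolidinium activation; the 1-aryl and 3-methyl groups of 9 both steer the quaternary carbon next to C1' ("ortho/para" orientation), and the formyl-endo transition state puts aryl and formyl cis. The catalyst holds 10 through boron and a formyl C–H···O contact and leaves the Si face of its C2 open, which should set both stereocentres of 11 as R,R in one event.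

Step 6
Reactants: 11 (1R,2R)-2-(7-methoxy-2-oxochromen-6-yl)-1,4-dimethylcyclohex-3-ene-1-carbaldehyde
Product: 12 6-[(1S,6R)-6-[(E)-2-iodoethenyl]-3,6-dimethylcyclohex-2-en-1-yl]-7-methoxychromen-2-one
Conditions: CHI3, CrCl2, THF–1,4-dioxane, 0 → 23 °C
Reagents that add atoms: iodoform, IC(I)I
Why: Takai iodo-olefination; the geminal dichromium species from CHI3 and CrCl2 adds to the aldehyde and eliminates to the E alkenyl iodide, a preference that is strongest for α-branched aldehydes. 11 has no α-hydrogen and cannot epimerise, the lactone is inert to divalent chromium in THF, and the change of descriptor at the benzylic carbon is a matter of priority only.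

Step 7
Reactants: 12 6-[(1S,6R)-6-[(E)-2-iodoethenyl]-3,6-dimethylcyclohex-2-en-1-yl]-7-methoxychromen-2-one
Product: 13 7-methoxy-6-[(1S,6S)-6-[(E)-4-methoxybut-1-en-3-ynyl]-3,6-dimethylcyclohex-2-en-1-yl]chromen-2-one
Conditions: ClCH2CH(OMe)2, LiNEt2 (3 equiv), THF, −78 → 0 °C; ZnCl2, 0 °C; then 12, Pd(PPh3)4 (5 mol %), THF, 23 °C
Reagents that add atoms: methoxyethynylzinc chloride, COC#C[Zn]Cl (made in the flask from 2-chloro-1,1-dimethoxyethane, COC(CCl)OC)
Why: Negishi coupling of an alkoxyethynylzinc halide with an alkenyl iodide, with retention of the E geometry. The acetylide arises from the chloroacetal by two eliminations and deprotonation, and transmetallation to zinc removes its basicity before the lactone is added.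

Step 8
Reactants: 14 3-oxocyclobutane-1-carboxylic acid
Product: 15 3-bromocyclobutan-1-one
Conditions: HgO, Br2, MgSO4, CH2Cl2, 40 °C
Reagents that add atoms: bromine, BrBr
Why: Hunsdiecker reaction in the Cristol–Firth modification; the acyl hypobromite loses CO2 and the cyclobutyl radical takes up bromine.

Step 9
Reactants: 15 3-bromocyclobutan-1-one
Product: 16 cyclobut-2-en-1-one
Conditions: n-Bu3N, 23 °C, then vacuum transfer into a −78 °C trap; kept as a cold toluene solution
Reagents that add atoms: none
Why: E1cB elimination of HBr from the β-bromo ketone; the high-boiling amine and its salt stay behind when the volatile enone is transferred.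

Step 10
Reactants: 13 7-methoxy-6-[(1S,6S)-6-[(E)-4-methoxybut-1-en-3-ynyl]-3,6-dimethylcyclohex-2-en-1-yl]chromen-2-one; 16 cyclobut-2-en-1-one
Product: 21 6-[(1S,6S)-6-[(E)-2-(2-hydroxy-6-methoxyphenyl)ethenyl]-3,6-dimethylcyclohex-2-en-1-yl]-7-methoxychromen-2-one, via vinylketene 17 (not isolated), via 4-vinylcyclobutenone adduct 18 (not isolated), via dienylketene 19 (not isolated), via cyclohexa-2,4-dienone 20 (not isolated)
Conditions: 16 (3 equiv, added over 6 h), toluene, 80 → 110 °C, dark; then K2CO3, MeOH, 0 °C; AcOH
Reagents that add atoms: none
Why: Danheiser benzannulation, a thermal pericyclic cascade of the vinylketene–alkoxyalkyne type. Reversible four-electron electrocyclic opening of 16 gives 17, whose electrophilic carbonyl carbon bonds to the nucleophilic alkyne carbon remote from oxygen (C8–C8a) while its α-carbon bonds to the methoxy-bearing carbon (C6–C7), a [2+2] cycloaddition that gives 18. Four-electron opening of 18 gives 19, and the benzene ring is then closed by a thermal disrotatory six-electron electrocyclisation that forms C4a–C8a and gives 20, which tautomerises to the phenol 21. No stereocentre is formed, and C1' and C6' lie far from the reacting atoms under neutral conditions, so ring C should keep its configuration. The regiochemistry that the step needs, OCH3 on C7 and C8' on C8 between the two oxygens, is secured by the polarisation that the methoxy group imposes on the alkyne. Chemoselectivity for the alkyne over C2'=C3', C7'=C8' and the electron-poor C3=C4 of coumarin A follows from the far higher nucleophilicity of the ynol ether. The methyl ether is kept on purpose because, unlike an ethyl or tert-butyl ynol ether, it cannot lose an alkene by retro-ene fragmentation at these temperatures, and the short methanolysis at the end returns any phenol that was acylated by 17.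

Step 11
Reactants: 21 6-[(1S,6S)-6-[(E)-2-(2-hydroxy-6-methoxyphenyl)ethenyl]-3,6-dimethylcyclohex-2-en-1-yl]-7-methoxychromen-2-one
Product: 23 2-hydroxy-4-methoxy-3-[(E)-2-[(1S,2S)-2-(7-methoxy-2-oxochromen-6-yl)-1,4-dimethylcyclohex-3-en-1-yl]ethenyl]benzaldehyde, via hydroxymethylphenol 22 (not isolated)
Conditions: MgCl2, Et3N, (CH2O)n, MeCN, 80 °C; aqueous citric acid, 0 °C
Reagents that add atoms: paraformaldehyde (reacting as formaldehyde), C=O
Why: Casnati–Skattebøl ortho-formylation; the chloromagnesium phenoxide delivers formaldehyde to the only free ortho position, C4a, and a second formaldehyde oxidises the benzylic alkoxide of 22 by hydride transfer. Triethylamine does not harm the lactone, and strong acid is avoided because of the electron-rich styrene.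

Step 12
Reactants: 23 2-hydroxy-4-methoxy-3-[(E)-2-[(1S,2S)-2-(7-methoxy-2-oxochromen-6-yl)-1,4-dimethylcyclohex-3-en-1-yl]ethenyl]benzaldehyde
Product: 26 7-methoxy-8-[(E)-2-[(1S,2S)-2-(7-methoxy-2-oxochromen-6-yl)-1,4-dimethylcyclohex-3-en-1-yl]ethenyl]chromen-2-one, via (E)-cinnamate ester 24 (not isolated), via (Z)-cinnamate ester 25 (not isolated)
Conditions: Ph3P=CHCO2Et, PhNEt2, 210 °C, argon, dark
Reagents that add atoms: ethyl (triphenyl-λ5-phosphanylidene)acetate, CCOC(=O)C=P(c1ccccc1)(c1ccccc1)c1ccccc1
Why: Wittig olefination with a stabilised ylide gives 24; at this temperature the cinnamate bond equilibrates with 25, which is removed by lactonisation onto the ortho hydroxyl with loss of ethanol. This is the standard closure for 8-substituted 7-methoxycoumarins.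

## Compound list

1 | 4-bromobenzene-1,3-diol | Oc1ccc(Br)c(O)c1 | starting material
2 | (RS)-2-hydroxybutanedioic acid | OC(CC(O)=O)C(O)=O | starting material
3 | 3-oxopropanoic acid (not isolated) | O=CCC(=O)O | intermediate
4 | 6-bromo-7-hydroxychromen-2-one | Oc1cc2oc(=O)ccc2cc1Br | intermediate
5 | 6-bromo-7-methoxychromen-2-one | COc1cc2oc(=O)ccc2cc1Br | intermediate
6 | 2-methylbut-3-en-2-ol | CC(C)(O)C=C | starting material
7 | 6-[(E)-3-hydroxy-3-methylbut-1-enyl]-7-methoxychromen-2-one | COc1cc2oc(=O)ccc2cc1/C=C/C(C)(C)O | intermediate
8 | triethylammonium salt of the N-(methoxycarbonyl)sulfamate ester of 7 (not isolated) | COc1cc2oc(=O)ccc2cc1/C=C/C(C)(C)OS(=O)(=O)[N-]C(=O)OC.CC[NH+](CC)CC | intermediate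
9 | 7-methoxy-6-[(E)-3-methylbuta-1,3-dienyl]chromen-2-one | COc1cc2oc(=O)ccc2cc1/C=C/C(C)=C | intermediate
10 | 2-methylprop-2-enal | CC(=C)C=O | starting material
11 | (1R,2R)-2-(7-methoxy-2-oxochromen-6-yl)-1,4-dimethylcyclohex-3-ene-1-carbaldehyde | COc1cc2oc(=O)ccc2cc1[C@H]1C=C(C)CC[C@@]1(C)C=O | intermediate
12 | 6-[(1S,6R)-6-[(E)-2-iodoethenyl]-3,6-dimethylcyclohex-2-en-1-yl]-7-methoxychromen-2-one | COc1cc2oc(=O)ccc2cc1[C@H]1C=C(C)CC[C@@]1(C)/C=C/I | intermediate
13 | 7-methoxy-6-[(1S,6S)-6-[(E)-4-methoxybut-1-en-3-ynyl]-3,6-dimethylcyclohex-2-en-1-yl]chromen-2-one | COc1cc2oc(=O)ccc2cc1[C@H]1C=C(C)CC[C@@]1(C)/C=C/C#COC | intermediate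
14 | 3-oxocyclobutane-1-carboxylic acid | O=C1CC(C1)C(=O)O | starting material
15 | 3-bromocyclobutan-1-one | O=C1CC(Br)C1 | intermediate
16 | cyclobut-2-en-1-one | O=C1C=CC1 | intermediate
17 | buta-1,3-dien-1-one (vinylketene, not isolated) | C=CC=C=O | intermediate
18 | 4-ethenyl-3-methoxy-2-[(E)-2-[(1S,2S)-2-(7-methoxy-2-oxochromen-6-yl)-1,4-dimethylcyclohex-3-en-1-yl]ethenyl]cyclobut-2-en-1-one (C4 of the four-membered ring unassigned, not isolated) | COc1cc2oc(=O)ccc2cc1[C@H]1C=C(C)CC[C@@]1(C)/C=C/C1=C(OC)C(C=C)C1=O | intermediate
19 | 3-methoxy-2-[(E)-2-[(1S,2S)-2-(7-methoxy-2-oxochromen-6-yl)-1,4-dimethylcyclohex-3-en-1-yl]ethenyl]hexa-1,3,5-trien-1-one (not isolated) | COc1cc2oc(=O)ccc2cc1[C@H]1C=C(C)CC[C@@]1(C)/C=C/C(=C=O)/C(OC)=C\C=C | intermediate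
20 | 3-methoxy-2-[(E)-2-[(1S,2S)-2-(7-methoxy-2-oxochromen-6-yl)-1,4-dimethylcyclohex-3-en-1-yl]ethenyl]cyclohexa-2,4-dien-1-one (not isolated) | COc1cc2oc(=O)ccc2cc1[C@H]1C=C(C)CC[C@@]1(C)/C=C/C1=C(OC)C=CCC1=O | intermediate
21 | 6-[(1S,6S)-6-[(E)-2-(2-hydroxy-6-methoxyphenyl)ethenyl]-3,6-dimethylcyclohex-2-en-1-yl]-7-methoxychromen-2-one | COc1cc2oc(=O)ccc2cc1[C@H]1C=C(C)CC[C@@]1(C)/C=C/c1c(OC)cccc1O | intermediate
22 | 6-[(1S,6S)-6-[(E)-2-[2-hydroxy-3-(hydroxymethyl)-6-methoxyphenyl]ethenyl]-3,6-dimethylcyclohex-2-en-1-yl]-7-methoxychromen-2-one (not isolated) | COc1cc2oc(=O)ccc2cc1[C@H]1C=C(C)CC[C@@]1(C)/C=C/c1c(OC)ccc(CO)c1O | intermediate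
23 | 2-hydroxy-4-methoxy-3-[(E)-2-[(1S,2S)-2-(7-methoxy-2-oxochromen-6-yl)-1,4-dimethylcyclohex-3-en-1-yl]ethenyl]benzaldehyde | COc1cc2oc(=O)ccc2cc1[C@H]1C=C(C)CC[C@@]1(C)/C=C/c1c(OC)ccc(C=O)c1O | intermediate
24 | ethyl (E)-3-[2-hydroxy-4-methoxy-3-[(E)-2-[(1S,2S)-2-(7-methoxy-2-oxochromen-6-yl)-1,4-dimethylcyclohex-3-en-1-yl]ethenyl]phenyl]prop-2-enoate (not isolated) | COc1cc2oc(=O)ccc2cc1[C@H]1C=C(C)CC[C@@]1(C)/C=C/c1c(OC)ccc(/C=C/C(=O)OCC)c1O | intermediate
25 | ethyl (Z)-3-[2-hydroxy-4-methoxy-3-[(E)-2-[(1S,2S)-2-(7-methoxy-2-oxochromen-6-yl)-1,4-dimethylcyclohex-3-en-1-yl]ethenyl]phenyl]prop-2-enoate (not isolated) | COc1cc2oc(=O)ccc2cc1[C@H]1C=C(C)CC[C@@]1(C)/C=C/c1c(OC)ccc(/C=C\C(=O)OCC)c1O | intermediate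
26 | 7-methoxy-8-[(E)-2-[(1S,2S)-2-(7-methoxy-2-oxochromen-6-yl)-1,4-dimethylcyclohex-3-en-1-yl]ethenyl]chromen-2-one | COc1cc2oc(=O)ccc2cc1[C@H]1C=C(C)CC[C@@]1(C)/C=C/c1c(OC)ccc2ccc(=O)oc12 | target

## Step count and least certain steps

Total step count: 12 (ten in the main line, two for the preparation of 16). Longest linear sequence: 10 steps (steps 1 to 7 and 10 to 12).

**Step 10 (key step).**
- What may go wrong: oligomerisation of 16 may outrun its ring opening and capture. The phenol may be acylated by the ketene as it forms. The ynol ether may hydrate or decompose during the long heating. All three have the same cause: the reactive partner is present only in a low stationary concentration while a sensitive alkyne waits.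
- Fallback: it sets out from 11 and comes back at 26. Olefination of 11 with Cl2CHBpin, CrCl2 and LiI in THF (the boron variant of the Takai reaction) should give 6-[(1S,6S)-3,6-dimethyl-6-[(E)-2-(4,4,5,5-tetramethyl-1,3,2-dioxaborolan-2-yl)ethenyl]cyclohex-2-en-1-yl]-7-methoxychromen-2-one F1. Suzuki–Miyaura coupling of F1 with 8-iodo-7-methoxychromen-2-one F2 (Pd(OAc)2, SPhos, K2CO3, 1,4-dioxane–water, 80 °C) would then bring in coumarin B intact and give 26 directly. F2 would be made from commercial 7-hydroxychromen-2-one by iodination at C8 (I2, KI, aqueous NH3) to 7-hydroxy-8-iodochromen-2-one F3, followed by methylation (MeI, K2CO3).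

**Step 5.**
- What may go wrong: insufficient face or endo selectivity, sequestration of the boron catalyst by the lactone carbonyl, or acid-induced oligomerisation of the electron-rich diene.
- Fallback: it sets out from 9 and comes back at 11, and separates the two stereocentres. An iminium-catalysed Diels–Alder reaction of 9 with acrolein would use (5S)-5-benzyl-2,2,3-trimethylimidazolidin-4-one hydrochloride (20 mol %) in MeCN–water at 23 °C. This is the antipode expected to leave the Si face of C2 of acrolein open, and it should set C1' and give the cis adduct (1R,2S)-2-(7-methoxy-2-oxochromen-6-yl)-4-methylcyclohex-3-ene-1-carbaldehyde F4. Methylation of the potassium enolate of F4 (KN(SiMe3)2, THF, −78 °C; MeI) should occur trans to the neighbouring aryl group and give 11.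

**Step 7.**
- What may go wrong: protonolysis or hydration of the alkoxyalkynyl metal or of the product, and opening of the lactone by residual amide or methoxide from the acetylide preparation.
- Fallback: it sets out from 12 and comes back at 13, and uses an isolated, neutral nucleophile. Tributyl(methoxyethynyl)stannane F5 would be prepared separately from lithium methoxyacetylide and Bu3SnCl, distilled, and coupled with 12 in a Stille reaction (PdCl2(MeCN)2, DMF, 23 °C).

**Step 12.**
- What may go wrong: thermal stress at 210 °C may cause geometric isomerisation of C7'=C8', cycloreversion of ring C, or a sigmatropic shift of the 1,5-diene.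
- Fallback: it sets out from 23 and comes back at 26, and no longer relies on thermal E to Z equilibration. Ketenylidenetriphenylphosphorane (Ph3P=C=C=O) in toluene at 110 °C should acylate the phenol to 6-formyl-3-methoxy-2-[(E)-2-[(1S,2S)-2-(7-methoxy-2-oxochromen-6-yl)-1,4-dimethylcyclohex-3-en-1-yl]ethenyl]phenyl (triphenyl-λ5-phosphanylidene)acetate F6. F6 would close the lactone by an intramolecular Wittig reaction, in which the ring enforces the cis geometry.

## Further compounds

F1 | step 10 | 6-[(1S,6S)-3,6-dimethyl-6-[(E)-2-(4,4,5,5-tetramethyl-1,3,2-dioxaborolan-2-yl)ethenyl]cyclohex-2-en-1-yl]-7-methoxychromen-2-one | COc1cc2oc(=O)ccc2cc1[C@H]1C=C(C)CC[C@@]1(C)/C=C/B1OC(C)(C)C(C)(C)O1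
F2 | step 10 | 8-iodo-7-methoxychromen-2-one | COc1ccc2ccc(=O)oc2c1I
F3 | step 10 | 7-hydroxy-8-iodochromen-2-one | Oc1ccc2ccc(=O)oc2c1I
F4 | step 5 | (1R,2S)-2-(7-methoxy-2-oxochromen-6-yl)-4-methylcyclohex-3-ene-1-carbaldehyde | COc1cc2oc(=O)ccc2cc1[C@H]1C=C(C)CC[C@H]1C=O
F5 | step 7 | tributyl(methoxyethynyl)stannane | CCCC[Sn](CCCC)(CCCC)C#COC
F6 | step 12 | 6-formyl-3-methoxy-2-[(E)-2-[(1S,2S)-2-(7-methoxy-2-oxochromen-6-yl)-1,4-dimethylcyclohex-3-en-1-yl]ethenyl]phenyl (triphenyl-λ5-phosphanylidene)acetate | COc1cc2oc(=O)ccc2cc1[C@H]1C=C(C)CC[C@@]1(C)/C=C/c1c(OC)ccc(C=O)c1OC(=O)C=P(c1ccccc1)(c1ccccc1)c1ccccc1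
A1 | alternative 1 | (1R,2R)-2-(7-methoxy-2-oxochromen-6-yl)-1,4-dimethylcyclohex-3-ene-1-carboxylic acid | COc1cc2oc(=O)ccc2cc1[C@H]1C=C(C)CC[C@@]1(C)C(=O)O
A2 | alternative 1 | (6S)-6-[(E)-2-(7-methoxy-2-oxochromen-6-yl)ethenyl]-3,6-dimethyloxan-2-one (C3 unassigned) | CC1CC[C@@](C)(/C=C/c2cc3ccc(=O)oc3cc2OC)OC1=O
A3 | alternative 2 | methyl 5-[(1S,6S)-6-ethenyl-3,6-dimethylcyclohex-2-en-1-yl]-2,4-dihydroxybenzoate | COC(=O)c1cc([C@H]2C=C(C)CC[C@@]2(C)C=C)c(O)cc1O
A4 | alternative 2 | methyl 6-(6-ethenyl-3,6-dimethylcyclohex-2-enyl)-7,7-dimethoxy-3,5-dioxoheptanoate (ring C as in 26, C6 of the chain unassigned) | COC(=O)CC(=O)CC(=O)C([C@H]1C=C(C)CC[C@@]1(C)C=C)C(OC)OC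
A5 | alternative 3 | (1R,2R)-2-(7-methoxy-2-oxochromen-6-yl)-1,4-dimethylcyclohex-3-ene-1-carbaldehyde (identical with 11) | COc1cc2oc(=O)ccc2cc1[C@H]1C=C(C)CC[C@@]1(C)C=O
A6 | alternative 3 | (2R,3R)-3-(7-methoxy-2-oxochromen-6-yl)-2-methyl-2-(3-methylbut-3-enyl)pent-4-enal | COc1cc2oc(=O)ccc2cc1[C@@H](C=C)[C@](C)(C=O)CCC(C)=C
A7 | alternative 3 | 2,5-dimethylhex-5-enal (racemic) | CC(CCC(C)=C)C=O
A8 | alternative 3 | 6-(1-hydroxyprop-2-enyl)-7-methoxychromen-2-one (racemic) | COc1cc2oc(=O)ccc2cc1C(O)C=C
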